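The question taken up here is how steeply the rate climbs with X near the cedar charge.

| flask | X | L | Q | time |
|---|---|---|---|---|
| cedar | 0.500 M | 0.600 M | 0.0400 M |  |
| maple | 0.200 M | 0.300 M | 0.0400 M |  |
| ash | 0.500 M | 0.300 M | 0.0400 M |  |
| elm | 1.50 M | 0.600 M | 0.0400 M |  |
| birch | 0.500 M | 0.600 M | 0.0100 M | 15 min |

- cedar run (time / min: [E] / M): 0.60: 0.010; 1.0: 0.020; 1.8: 0.041; 3.0: 0.069; 5.1: 0.100; 8.8: 0.170; 15: 0.246
- maple run (time / min: [E] / M): 0.60: 0.003; 1.0: 0.003; 1.8: 0.017; 3.0: 0.026; 5.1: 0.039; 8.8: 0.054; 15: 0.082
- ash run (time / min: [E] / M): 0.60: 0.007; 1.0: 0.017; 1.8: 0.026; 3.0: 0.034; 5.1: 0.058; 8.8: 0.094; 15: 0.146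
- elm run (time / min: [E] / M): 0.60: 0.032; 1.0: 0.049; 1.8: 0.078; 3.0: 0.125; 5.1: 0.195; 8.8: 0.309; 15: 0.423

(readings scatter by 0.004 M)

- Overall: X + L -> E, with Q as catalyst.
- Constant volume, constant temperature.
- What is held in complexes is read along with the free species.
- An order is taken over about fifteen percent of the charge, up and down.

- order of the initial rate in [L], near the charge of the cedar run, the rate being that where two percent of its X are E
- order of the initial rate in [X], near the charge of the cedar run, the rate being that where two percent of its X are E (one fixed amount of E, the same in the runs compared)
- the maple run starts with 0.300 M less of X and of L than the cedar run, and with no E. Compared where both hold the same amount of X, once fifteen percent of what the maple run was charged with has turned into E, is the maple run faster, slower or alike (within a tenth)?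
- E in the birch run at 15 min, as a share of the X charged

Cedar and elm carry the same L and Q and differ in X. At one time they have made different amounts of E, so they are compared at one amount of E, where both have used the same L. Elm reads 0.125 M at 3.0 min. Cedar, read between its readings, reaches that amount at 6.42 min, which is 2.14 times as long. Set against the charged ratio of X, 3.00, this gives a first order of 0.693.

That answer goes back in, because the cedar run loses a larger share of its X on the way. Halfway to that amount of E, cedar has 0.438 M of X left and elm 1.44 M, a ratio of 3.29. The same-product order, an apparent order in X for two runs charged alike in L and Q, is the logarithm of the ratio of times to one amount of E over the logarithm of the ratio of X held halfway there: 0.640, a reading that carries the scatter and spans the X of cedar to elm.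

For the opposite outcome, a rate in proportion to X, the time ratio would have to equal 3.29, and cedar would need 9.86 min to reach 0.125 M. Yet the cedar run already reads 0.170 M at 8.8 min, which is 11.3 standard deviations above that amount.

The forecast gave 0.85 in L, 0.55 in X, alike for maple against cedar, and 17% for birch. Of X it said “Tripling X gives only about 2.1”. The reckoning above stands higher on X, at 0.640 against 0.55.

The flask gives 0.75 in L, 0.67 in X, alike for maple against cedar, with a ratio of 1.0, and 16.5% for birch.

    Q + L ⇌ QL, settled at all times (0.6300 M⁻¹)
    QL + X → E + Q (9.720 M⁻¹ min⁻¹)
    2 X ⇌ X2, settled at all times (2.500 M⁻¹)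

The forecast and the flask part on X, 0.55 against 0.67. The pairing of X to X2 holds the order in X at 0.67, against 1.0 without the pairing. Elm against cedar shows the flattening: 3.00 times the X gave 2.0 times the cedar rate where the same small amount of E had been made, and the same-product order of 0.640 reads that flattening from the readings. Ash and maple share their L, and ash read between its readings reaches a quarter of maple's X as E at 4.40 min. Scaling that time by the ratio of X held halfway there, raised to the same-product order, gives 8.33 min for the maple run, which the flask puts at 7.99 min.

Readings and results were generated by integration for substances that don't exist; the scatter is artificial.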